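**Strategy.** Coelenterazine is disconnected at N7 of its pyrazine ring: both bonds to that nitrogen, N7–C6 and N7–C8, are traced back to ammonia and a 1,5-diketone. The route uses the fact that N7 is flanked by aryl-bearing C6 and benzyl-bearing C8; each is drawn back to a carbonyl carbon, C8 in an acyl substituent at C8a and C6 in the phenacyl chain at N4 of an intact imidazolone ring. The precursor is thus a (Z)-4-(4-hydroxybenzylidene)imidazol-5-one with N-(4-hydroxyphenacyl) and C-phenylacetyl groups, released by a neutral oxidation so that it never meets base. One ammonium acetate treatment closes the pyrazine ring to dehydrocoelenterazine, which borohydride reduces to the target.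

Key step: step 6

Assumption: the target has no stereocentre and no stereogenic double bond, so the achiral compound is the single species asked for; the carbinol centre in 1–3, 5, 8, 9, 11 and 12 is used racemic and disappears in step 5, and the only stereo-element to hold is the Z-arylidene of 9–16.

**Step 1**
Reactants: 1 (±)-3-phenyllactic acid (2-hydroxy-3-phenylpropanoic acid)
Product: 3 2-acetoxy-3-phenylpropanoyl chloride (racemic), via 2-acetoxy-3-phenylpropanoic acid 2 (not isolated)
Conditions: AcCl (neat), 25→50 °C; evaporate; SOCl2, cat. DMF, 50 °C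
Reagents that add atoms: acetyl chloride CC(=O)Cl; thionyl chloride O=S(Cl)Cl
Why: O-acetylation of an α-hydroxy acid with acetyl chloride followed by acid chloride formation with thionyl chloride is the standard entry to α-acyloxy acyl chlorides, and it places the future C8 oxygen in the chain at the alcohol level so that no C–H oxidation is needed later.

**Step 2**
Reactants: 3 2-acetoxy-3-phenylpropanoyl chloride; 4 glycine
Product: 5 N-(2-acetoxy-3-phenylpropanoyl)glycine (racemic)
Conditions: NaHCO3, H2O/THF, 0 °C→rt; then HCl to pH 2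
Reagents that add atoms: none
Why: Schotten–Baumann N-acylation of glycine, run at bicarbonate pH so that the secondary acetate is not hydrolysed.

**Step 3**
Reactants: 5 N-(2-acetoxy-3-phenylpropanoyl)glycine; 6 4-hydroxybenzaldehyde
Product: 9 (Z)-4-(4-acetoxybenzylidene)-2-(1-acetoxy-2-phenylethyl)oxazol-5(4H)-one, via 4-acetoxybenzaldehyde 7 (not isolated), via 2-(1-acetoxy-2-phenylethyl)oxazol-5(4H)-one 8 (not isolated)
Conditions: Ac2O, NaOAc, 90 °C
Reagents that add atoms: acetic anhydride CC(=O)OC(C)=O
Why: Erlenmeyer–Plöchl azlactone synthesis, in which acetic anhydride acetylates the phenol and cyclodehydrates 5 to oxazolone 8, whose C4 enolate condenses with 7 to the thermodynamically preferred Z-arylidene; once C4 is fully substituted the ring can no longer enolise, so the side-chain acetate is no longer at risk.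

**Step 4**
Reactants: 9 (Z)-4-(4-acetoxybenzylidene)-2-(1-acetoxy-2-phenylethyl)oxazol-5(4H)-one; 10 2-amino-1-(4-hydroxyphenyl)ethanone hydrochloride
Product: 12 (Z)-2-(1-hydroxy-2-phenylethyl)-4-(4-hydroxybenzylidene)-1-[2-(4-hydroxyphenyl)-2-oxoethyl]-1H-imidazol-5(4H)-one, via ring-opened diamide 11 (not isolated)
Conditions: (i) Et3N, MeCN, 0 °C→rt; (ii) K2CO3, MeOH, 65 °C; AcOH to pH 6
Reagents that add atoms: none
Why: Azlactone aminolysis followed by base-mediated cyclodehydration of the dehydroamino acid diamide is the standard route to 1-substituted 4-arylidene-imidazol-5-ones and fixes the phenacyl group on the correct nitrogen without an ambident alkylation; carbonate in methanol also removes both acetates, the aryl ketone is shielded as its phenoxide (a vinylogous carboxylate) during the basic stage, and the Z-alkene is retained as the stable isomer.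

**Step 5**
Reactants: 12 (Z)-2-(1-hydroxy-2-phenylethyl)-4-(4-hydroxybenzylidene)-1-[2-(4-hydroxyphenyl)-2-oxoethyl]-1H-imidazol-5(4H)-one
Product: 13 (Z)-4-(4-hydroxybenzylidene)-1-[2-(4-hydroxyphenyl)-2-oxoethyl]-2-(2-phenylacetyl)-1H-imidazol-5(4H)-one
Conditions: IBX, DMSO, 25 °C; aqueous work-up without base; used at once
Reagents that add atoms: none
Why: IBX oxidation of a secondary alcohol to the ketone under neutral conditions, to which the two electron-poor phenols should be inert; any cyclic hemiketal form of 12 should reopen as the open alcohol is consumed, and the absence of base should keep the new benzylic ketone from aldol closure onto the phenacyl carbonyl.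

**Step 6**
Reactants: 13 (Z)-4-(4-hydroxybenzylidene)-1-[2-(4-hydroxyphenyl)-2-oxoethyl]-2-(2-phenylacetyl)-1H-imidazol-5(4H)-one
Product: 16 (Z)-8-benzyl-2-(4-hydroxybenzylidene)-6-(4-hydroxyphenyl)imidazo[1,2-a]pyrazin-3(2H)-one (dehydrocoelenterazine), via C8 ketimine 14 (not isolated), via cyclic carbinolamine 15 (not isolated)
Conditions: NH4OAc (15 equiv), AcOH, 80 °C, Ar
Reagents that add atoms: ammonium acetate CC(=O)[O-].[NH4+]
Why: Proposed new method: ammonia from the acetate buffer should add to the C8 ketone, the most electrophilic carbonyl because it sits on the amidine carbon C8a, to give ketimine 14, whose nitrogen then attacks the aryl ketone C6 in a 6-exo-trig closure to carbinolamine 15; loss of water across C6–C5 completes the pyrazine ring with N7–C8 and N7–C6 in place. The closest known reaction type is the ammonium acetate cyclocondensation of 1-(2-oxoalkyl)-2-acyl pyrroles, imidazoles and benzimidazoles to azolo[1,2-a]pyrazines (a 1,5-dicarbonyl/ammonia aza-annulation), which has not been run on a non-aromatic 4-arylidene-imidazol-5-one. Two ketones plus ammonia are already at the oxidation level of the quinoid pyrazine in 16, so no oxidant is required. No stereocentre remains in 16 (the C6 centre of 15 is transient), and the Z-arylidene, the thermodynamic isomer, is carried through. The step needs N-closure at the two ketones to win over aldol closure of the benzylic carbon onto C6, conjugate addition of ammonia to the arylidene and ammonolysis of the C3 acylamidine; a large excess of ammonium acetate in acetic acid (no enolate, reversible amine adducts), the high electrophilicity of the α-amidino ketone and the fully substituted C2 (no acidic C2–H) should secure this.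

**Step 7**
Reactants: 16 (Z)-dehydrocoelenterazine
Product: 17 coelenterazine, 8-benzyl-2-(4-hydroxybenzyl)-6-(4-hydroxyphenyl)imidazo[1,2-a]pyrazin-3(7H)-one
Conditions: NaBH4, degassed MeOH, 0 °C, Ar; then AcOH
Reagents that add atoms: none
Why: Vinylogous conjugate hydride addition to the exocyclic benzylidene carbon should give the N7-centred imidazopyrazinone anion, protonated on acidification; this borohydride reduction of dehydrocoelenterazine is a known transformation, creates no stereocentre, and is run without oxygen because the product anion autoxidises.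

**Compound list**
1 | (±)-3-phenyllactic acid | OC(Cc1ccccc1)C(=O)O | starting material
2 | 2-acetoxy-3-phenylpropanoic acid (racemic) | CC(=O)OC(Cc1ccccc1)C(=O)O | intermediate (not isolated)
3 | 2-acetoxy-3-phenylpropanoyl chloride (racemic) | CC(=O)OC(Cc1ccccc1)C(Cl)=O | intermediate
4 | glycine | NCC(=O)O | starting material
5 | N-(2-acetoxy-3-phenylpropanoyl)glycine (racemic) | CC(=O)OC(Cc1ccccc1)C(=O)NCC(=O)O | intermediate
6 | 4-hydroxybenzaldehyde | O=Cc1ccc(O)cc1 | starting material
7 | 4-acetoxybenzaldehyde | CC(=O)Oc1ccc(C=O)cc1 | intermediate (not isolated)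
8 | 2-(1-acetoxy-2-phenylethyl)oxazol-5(4H)-one (racemic) | CC(=O)OC(Cc1ccccc1)C1=NCC(=O)O1 | intermediate (not isolated)
9 | (Z)-4-(4-acetoxybenzylidene)-2-(1-acetoxy-2-phenylethyl)oxazol-5(4H)-one (racemic) | CC(=O)OC(Cc1ccccc1)C1=N/C(=C\c2ccc(OC(C)=O)cc2)C(=O)O1 | intermediate
10 | 2-amino-1-(4-hydroxyphenyl)ethanone hydrochloride | Cl.NCC(=O)c1ccc(O)cc1 | starting material
11 | 4-[(Z)-2-[(2-acetoxy-3-phenylpropanoyl)amino]-3-{[2-(4-hydroxyphenyl)-2-oxoethyl]amino}-3-oxoprop-1-enyl]phenyl acetate (racemic) | CC(=O)OC(Cc1ccccc1)C(=O)N/C(=C\c1ccc(OC(C)=O)cc1)C(=O)NCC(=O)c1ccc(O)cc1 | intermediate (not isolated)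
12 | (Z)-2-(1-hydroxy-2-phenylethyl)-4-(4-hydroxybenzylidene)-1-[2-(4-hydroxyphenyl)-2-oxoethyl]-1H-imidazol-5(4H)-one (racemic) | OC(Cc1ccccc1)C1=N/C(=C\c2ccc(O)cc2)C(=O)N1CC(=O)c1ccc(O)cc1 | intermediate
13 | (Z)-4-(4-hydroxybenzylidene)-1-[2-(4-hydroxyphenyl)-2-oxoethyl]-2-(2-phenylacetyl)-1H-imidazol-5(4H)-one | O=C(Cc1ccccc1)C1=N/C(=C\c2ccc(O)cc2)C(=O)N1CC(=O)c1ccc(O)cc1 | intermediate
14 | (Z)-4-(4-hydroxybenzylidene)-1-[2-(4-hydroxyphenyl)-2-oxoethyl]-2-(1-imino-2-phenylethyl)-1H-imidazol-5(4H)-one | N=C(Cc1ccccc1)C1=N/C(=C\c2ccc(O)cc2)C(=O)N1CC(=O)c1ccc(O)cc1 | intermediate (not isolated)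
15 | (Z)-8-benzyl-6-hydroxy-2-(4-hydroxybenzylidene)-6-(4-hydroxyphenyl)-5,6-dihydroimidazo[1,2-a]pyrazin-3(2H)-one (racemic at C6) | O=C1/C(=C/c2ccc(O)cc2)N=C2C(Cc3ccccc3)=NC(O)(c3ccc(O)cc3)CN12 | intermediate (not isolated)
16 | (Z)-dehydrocoelenterazine | O=C1/C(=C/c2ccc(O)cc2)N=C2C(Cc3ccccc3)=NC(c3ccc(O)cc3)=CN12 | intermediate
17 | coelenterazine | O=c1c(Cc2ccc(O)cc2)nc2c(Cc3ccccc3)[nH]c(-c3ccc(O)cc3)cn1-2 | target

**Step count.** Total steps: 7. Longest linear sequence: 7 steps (1 to 17).

**Steps most likely to fail**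

1. Step 6 (Proposed new method). The ring could close through carbon instead of nitrogen (acid-catalysed aldol condensation of the benzylic methylene onto the C6 ketone), the imidazolone could be opened by ammonolysis, or ammonia could add irreversibly to the arylidene. The fallback uses known chemistry, sets out from 6 and rejoins the route at 17. Compound 6 is silylated (TBSCl, imidazole, DMF) to 4-(tert-butyldimethylsilyloxy)benzaldehyde F1, reduced (NaBH4, MeOH) to [4-(tert-butyldimethylsilyloxy)phenyl]methanol F2 and converted (MsCl, Et3N, CH2Cl2) into 4-(tert-butyldimethylsilyloxy)benzyl chloride F3. Magnesium in THF gives [4-(tert-butyldimethylsilyloxy)benzyl]magnesium chloride F4, which is added to ethyl diethoxyacetate at −78 °C to give 3-[4-(tert-butyldimethylsilyloxy)phenyl]-1,1-diethoxypropan-2-one F5. Separately, commercial 3,5-dibromopyrazin-2-amine is benzylated at C3 by Negishi coupling (BnZnBr, Pd(PPh3)2Cl2, THF) to 3-benzyl-5-bromopyrazin-2-amine F6 and arylated by Suzuki coupling (4-hydroxyphenylboronic acid, Pd(PPh3)4, Na2CO3) to coelenteramine F7. Condensation of F5 with F7 in degassed aqueous HCl/ethanol at 80 °C (amine on the ketone, ring nitrogen on the unmasked aldehyde, silyl ether cleaved in the same pot) should give 17 directly, by-passing 13 and 16.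

2. Step 3. The side-chain acetate could be lost from oxazolone enolate 8 (vinylogous elimination to a 2-alkylidene pseudo-azlactone) before the aldehyde condenses. The fallback sets out from 3 and rejoins at 9 without passing through a C4-unsubstituted oxazolone. Compound 3 with aqueous ammonia gives 2-acetoxy-3-phenylpropanamide F8. Acid-catalysed condensation of F8 with commercial 4-hydroxyphenylpyruvic acid (TsOH, toluene, Dean–Stark) gives (Z)-2-[(2-acetoxy-3-phenylpropanoyl)amino]-3-(4-hydroxyphenyl)acrylic acid F9. Acetic anhydride with sodium acetate at 60 °C then acetylates the phenol and cyclodehydrates F9 to 9.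

3. Step 4. The liberated α-aminoketone could self-condense to a dihydropyrazine, or an amide nitrogen could add to the ketone in place of imidazolone closure. The fallback sets out from 9 and rejoins at 12, bringing the side chain in at the alcohol level. Compound 9 is opened with commercial (±)-octopamine hydrochloride (Et3N, MeCN) to 4-[(Z)-2-[(2-acetoxy-3-phenylpropanoyl)amino]-3-{[2-hydroxy-2-(4-hydroxyphenyl)ethyl]amino}-3-oxoprop-1-enyl]phenyl acetate F10. This is cyclised and deacetylated (K2CO3, MeOH, 65 °C) to (Z)-1-[2-hydroxy-2-(4-hydroxyphenyl)ethyl]-2-(1-hydroxy-2-phenylethyl)-4-(4-hydroxybenzylidene)-1H-imidazol-5(4H)-one F11, a mixture of diastereomers. DDQ in dioxane at room temperature then oxidises only the 4-hydroxybenzylic alcohol, giving 12.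

**Further compounds**
F1 | step 6 | 4-(tert-butyldimethylsilyloxy)benzaldehyde | CC(C)(C)[Si](C)(C)Oc1ccc(C=O)cc1
F2 | step 6 | [4-(tert-butyldimethylsilyloxy)phenyl]methanol | CC(C)(C)[Si](C)(C)Oc1ccc(CO)cc1
F3 | step 6 | 4-(tert-butyldimethylsilyloxy)benzyl chloride | CC(C)(C)[Si](C)(C)Oc1ccc(CCl)cc1
F4 | step 6 | [4-(tert-butyldimethylsilyloxy)benzyl]magnesium chloride | CC(C)(C)[Si](C)(C)Oc1ccc(C[Mg]Cl)cc1
F5 | step 6 | 3-[4-(tert-butyldimethylsilyloxy)phenyl]-1,1-diethoxypropan-2-one | CCOC(OCC)C(=O)Cc1ccc(O[Si](C)(C)C(C)(C)C)cc1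
F6 | step 6 | 3-benzyl-5-bromopyrazin-2-amine | Nc1ncc(Br)nc1Cc1ccccc1
F7 | step 6 | coelenteramine, 4-(5-amino-6-benzylpyrazin-2-yl)phenol | Nc1ncc(-c2ccc(O)cc2)nc1Cc1ccccc1
F8 | step 3 | 2-acetoxy-3-phenylpropanamide (racemic) | CC(=O)OC(Cc1ccccc1)C(N)=O
F9 | step 3 | (Z)-2-[(2-acetoxy-3-phenylpropanoyl)amino]-3-(4-hydroxyphenyl)acrylic acid (racemic) | CC(=O)OC(Cc1ccccc1)C(=O)N/C(=C\c1ccc(O)cc1)C(=O)O
F10 | step 4 | 4-[(Z)-2-[(2-acetoxy-3-phenylpropanoyl)amino]-3-{[2-hydroxy-2-(4-hydroxyphenyl)ethyl]amino}-3-oxoprop-1-enyl]phenyl acetate (diastereomer mixture) | CC(=O)OC(Cc1ccccc1)C(=O)N/C(=C\c1ccc(OC(C)=O)cc1)C(=O)NCC(O)c1ccc(O)cc1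
F11 | step 4 | (Z)-1-[2-hydroxy-2-(4-hydroxyphenyl)ethyl]-2-(1-hydroxy-2-phenylethyl)-4-(4-hydroxybenzylidene)-1H-imidazol-5(4H)-one (diastereomer mixture) | OC(Cc1ccccc1)C1=N/C(=C\c2ccc(O)cc2)C(=O)N1CC(O)c1ccc(O)cc1
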